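Assumption: the SMILES is read as the (3R,4R)-trans-lactone whose ring B carries a threo-(7R,8R) guaiacylglycerol 8-aryl ether; (4S)-4-benzyl-3-(chloroacetyl)-1,3-oxazolidin-2-one is taken as a catalogue reagent.

**Retrosynthetic overview**
- Target ⇐ one hydrogenolysis of a trans-lactone in which both phenols are benzyl ethers and the 7,9-diol is a benzylidene acetal.
- Lactone (last ring formed) ⇐ γ-hydroxy ester ⇐ imide/ester succinate. Its central α,α′ bond (lactone C3–C4) comes from an iron-mediated oxidative heterocoupling of two enolates: the ring B imide (auxiliary sets C4) and the ring A methyl ester (C3 set afterwards by epimerisation to trans).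
- Ring B imide ⇐ threo aryloxy-diol from an Evans syn-aldol of an aryloxyacetyl imide with O-benzylvanillin, reductive auxiliary removal, then the 1,3-dioxane ring (first ring formed).
- Both halves come from methyl dihydroferulate; one auxiliary, (4S)-4-benzyloxazolidin-2-one, serves both stereo-defining steps.

Abbreviations: ArA = 4-benzyloxy-3-methoxyphenyl; ArB = 4-{[(2S,4R,5R)-4-(4-benzyloxy-3-methoxyphenyl)-2-phenyl-1,3-dioxan-5-yl]oxy}-3-methoxyphenyl; Xs = (4S)-4-benzyl-2-oxo-1,3-oxazolidin-3-yl. Side-chain carbons: C7 (benzylic carbinol), C8 (aryloxy carbon), C9 (CH2OH).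

**Step 1**
Reactants: 1 methyl 3-(4-hydroxy-3-methoxyphenyl)propanoate; 2 (4S)-4-benzyl-3-(chloroacetyl)-1,3-oxazolidin-2-one
Product: 3 methyl 3-{4-[2-oxo-2-Xs-ethoxy]-3-methoxyphenyl}propanoate
Conditions: K2CO3 (1.5 equiv), MeCN, 40 °C
Reagents that add atoms: none
Why: Williamson ether synthesis, in which SN2 attack of the phenoxide on the activated α-chloro imide outruns acyl transfer under mild carbonate conditions and leaves the auxiliary stereocentre untouched.

**Step 2**
Reactants: 3 methyl 3-{4-[2-oxo-2-Xs-ethoxy]-3-methoxyphenyl}propanoate; 4 4-benzyloxy-3-methoxybenzaldehyde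
Product: 7 methyl 3-[4-{[(1R,2S)-1-(4-benzyloxy-3-methoxyphenyl)-1-hydroxy-3-oxo-3-Xs-propan-2-yl]oxy}-3-methoxyphenyl]propanoate, via Z dibutylboron enolate 5 (not isolated), via dibutylboron aldolate 6 (not isolated)
Conditions: Bu2BOTf (1.2 equiv), iPr2NEt (1.4 equiv), CH2Cl2, −78 → 0 °C; then 4, −78 → 0 °C; H2O2, MeOH, pH 7 buffer, 0 °C
Reagents that add atoms: none
Why: Evans syn-aldol reaction, in which soft enolisation gives only the Z boron enolate of the imide (the methyl ester is not enolised) and a closed Zimmerman–Traxler transition state with the aldehyde on the enolate face remote from the 4-benzyl group sets (2S,3R) in the acyl chain, which is the threo (7R,8R) pair of the target.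

**Step 3**
Reactants: 7 the syn-aldol adduct
Product: 9 3-[4-{[(1R,2R)-1-(4-benzyloxy-3-methoxyphenyl)-1,3-dihydroxypropan-2-yl]oxy}-3-methoxyphenyl]propanoic acid, via diol methyl ester 8 (not isolated)
Conditions: NaBH4 (4 equiv), THF/H2O (4:1), 0 °C → rt; then LiOH·H2O (3 equiv), rt; cold dilute HCl to pH 3–4
Reagents that add atoms: lithium hydroxide, [Li+].[OH-]
Why: Chemoselective borohydride reductive cleavage of the activated N-acyl oxazolidinone leaves the methyl ester, which is then saponified in the same pot so that the auxiliary is removed by extracting the basic solution; no stereocentre is touched.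

**Step 4**
Reactants: 9 the dihydroxy acid
Product: 10 3-ArB-propanoic acid (benzylidene acetal of the 7,9-diol)
Conditions: PhCH(OMe)2 (1.5 equiv), CSA (5 mol %), 4 Å MS, CH2Cl2, rt
Reagents that add atoms: benzaldehyde dimethyl acetal, COC(OC)c1ccccc1
Why: Acid-catalysed transacetalisation under thermodynamic control closes the six-membered 1,3-dioxane and sets the new acetal centre as 2S, with the phenyl equatorial and cis to the equatorial C4 aryl group.

**Step 5**
Reactants: 10 3-ArB-propanoic acid; 11 (4S)-4-benzyl-1,3-oxazolidin-2-one (commercial; also recovered from steps 3 and 8)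
Product: 13 (4S)-4-benzyl-3-(3-ArB-propanoyl)-1,3-oxazolidin-2-one, via mixed pivalic anhydride 12 (not isolated)
Conditions: PivCl (1.1 equiv), Et3N (2.5 equiv), THF, −20 °C; then 11, LiCl (1.1 equiv), −20 °C → rt
Reagents that add atoms: none
Why: N-acylation of the oxazolidinone through the mixed pivalic anhydride (LiCl-promoted one-pot protocol) is mild enough for the benzylidene acetal and installs the auxiliary that will control lactone C4.

**Step 6**
Reactants: 1 methyl 3-(4-hydroxy-3-methoxyphenyl)propanoate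
Product: 14 methyl 3-ArA-propanoate
Conditions: BnBr (1.1 equiv), K2CO3 (1.5 equiv), DMF, rt
Reagents that add atoms: benzyl bromide, BrCc1ccccc1
Why: Williamson ether synthesis on the only acidic hydroxyl, with no stereochemistry involved.

**Step 7**
Reactants: 13 (4S)-4-benzyl-3-(3-ArB-propanoyl)-1,3-oxazolidin-2-one (1.0 equiv); 14 methyl 3-ArA-propanoate (1.5 equiv)
Product: 17 (4S)-4-benzyl-3-[(2R,3RS)-4-ArA-2-(ArB-methyl)-3-(methoxycarbonyl)butanoyl]-1,3-oxazolidin-2-one (mixture of C3 epimers), via imide lithium Z-enolate 15 (not isolated), via ester lithium enolate 16 (not isolated)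
Conditions: LiN(iPr)2 (2.6 equiv), THF, −78 °C, 30 min; then Fe(acac)3 (iron tris(acetylacetonate), 2.6 equiv) in THF, −78 °C → rt
Reagents that add atoms: none
Why: Oxidative enolate heterocoupling, in which single-electron oxidation by trivalent iron turns one of two nucleophilic α-carbons into an electrophilic α-carbonyl radical that the other enolate captures (a polarity reversal of one enolate); the chelated Z-imide enolate reacts on the face opposite the 4-benzyl group, as in an Evans alkylation, so C2 is set as R (future lactone C4), while the ester-side centre forms as a mixture that step 9 corrects.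

**Step 8**
Reactants: 17 the coupled imide ester
Product: 18 methyl (2RS,3R)-2-(ArA-methyl)-4-ArB-3-(hydroxymethyl)butanoate (mixture of C2 epimers; used crude)
Conditions: NaBH4 (4 equiv), THF/H2O (4:1), 0 °C → rt; aq. NH4Cl
Reagents that add atoms: none
Why: Chemoselective borohydride reductive cleavage of the imide leaves the hindered methyl ester and the acetal and does not touch the adjacent stereocentre; any lactone that forms in the flask is carried into step 9.

**Step 9**
Reactants: 18 the hydroxy ester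
Product: 19 (3R,4R)-3-(ArA-methyl)-4-(ArB-methyl)oxolan-2-one
Conditions: KOtBu (0.3 equiv), THF, 0 °C → rt; AcOH quench
Reagents that add atoms: none
Why: Base-mediated lactonisation with thermodynamic epimerisation, in which the alkoxide closes the five-membered ring and reversible enolisation at C3 funnels both epimers into the more stable trans lactone, so C3 becomes R relative to the fixed C4 (R).

**Step 10**
Reactants: 19 the protected trans-lactone
Product: 20 (3R,4R)-4-[4-{[(1R,2R)-1,3-dihydroxy-1-(4-hydroxy-3-methoxyphenyl)propan-2-yl]oxy}-3-methoxybenzyl]-3-(4-hydroxy-3-methoxybenzyl)oxolan-2-one (target)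
Conditions: H2 (1 atm), palladium on carbon (10 % Pd/C), EtOAc/MeOH (1:1), rt
Reagents that add atoms: none
Why: Catalytic hydrogenolysis cleaves both aryl benzyl ethers and the benzylidene acetal in one neutral operation that leaves the lactone, the aryl methyl ethers and the secondary benzylic alcohol intact; no stereocentre is affected.

**Compound list**
1 | methyl 3-(4-hydroxy-3-methoxyphenyl)propanoate | COC(=O)CCc1ccc(O)c(OC)c1 | starting material
2 | (4S)-4-benzyl-3-(chloroacetyl)-1,3-oxazolidin-2-one | O=C(CCl)N1[C@@H](Cc2ccccc2)COC1=O | starting material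
3 | methyl 3-{4-[2-oxo-2-Xs-ethoxy]-3-methoxyphenyl}propanoate | COC(=O)CCc1ccc(OCC(=O)N2[C@@H](Cc3ccccc3)COC2=O)c(OC)c1 | intermediate
4 | 4-benzyloxy-3-methoxybenzaldehyde | O=Cc1ccc(OCc2ccccc2)c(OC)c1 | starting material
5 | Z dibutylboron enolate of 3 (aryloxy group cis to O–B) | COC(=O)CCc1ccc(O/C=C(\OB(CCCC)CCCC)N2[C@@H](Cc3ccccc3)COC2=O)c(OC)c1 | intermediate
6 | dibutylboron aldolate of 7 (boron on the benzylic oxygen) | COC(=O)CCc1ccc(O[C@H](C(=O)N2[C@@H](Cc3ccccc3)COC2=O)[C@H](OB(CCCC)CCCC)c2ccc(OCc3ccccc3)c(OC)c2)c(OC)c1 | intermediate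
7 | methyl 3-[4-{[(1R,2S)-1-(4-benzyloxy-3-methoxyphenyl)-1-hydroxy-3-oxo-3-Xs-propan-2-yl]oxy}-3-methoxyphenyl]propanoate | COC(=O)CCc1ccc(O[C@H](C(=O)N2[C@@H](Cc3ccccc3)COC2=O)[C@H](O)c2ccc(OCc3ccccc3)c(OC)c2)c(OC)c1 | intermediate
8 | methyl 3-[4-{[(1R,2R)-1-(4-benzyloxy-3-methoxyphenyl)-1,3-dihydroxypropan-2-yl]oxy}-3-methoxyphenyl]propanoate | COC(=O)CCc1ccc(O[C@H](CO)[C@H](O)c2ccc(OCc3ccccc3)c(OC)c2)c(OC)c1 | intermediate
9 | 3-[4-{[(1R,2R)-1-(4-benzyloxy-3-methoxyphenyl)-1,3-dihydroxypropan-2-yl]oxy}-3-methoxyphenyl]propanoic acid | OC(=O)CCc1ccc(O[C@H](CO)[C@H](O)c2ccc(OCc3ccccc3)c(OC)c2)c(OC)c1 | intermediate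
10 | 3-[4-{[(2S,4R,5R)-4-(4-benzyloxy-3-methoxyphenyl)-2-phenyl-1,3-dioxan-5-yl]oxy}-3-methoxyphenyl]propanoic acid | OC(=O)CCc1ccc(O[C@@H]2CO[C@H](c3ccccc3)O[C@@H]2c2ccc(OCc3ccccc3)c(OC)c2)c(OC)c1 | intermediate
11 | (4S)-4-benzyl-1,3-oxazolidin-2-one | O=C1N[C@@H](Cc2ccccc2)CO1 | starting material
12 | mixed pivalic anhydride of 10 | CC(C)(C)C(=O)OC(=O)CCc1ccc(O[C@@H]2CO[C@H](c3ccccc3)O[C@@H]2c2ccc(OCc3ccccc3)c(OC)c2)c(OC)c1 | intermediate
13 | (4S)-4-benzyl-3-(3-ArB-propanoyl)-1,3-oxazolidin-2-one | O=C(CCc1ccc(O[C@@H]2CO[C@H](c3ccccc3)O[C@@H]2c2ccc(OCc3ccccc3)c(OC)c2)c(OC)c1)N1[C@@H](Cc2ccccc2)COC1=O | intermediate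
14 | methyl 3-(4-benzyloxy-3-methoxyphenyl)propanoate | COC(=O)CCc1ccc(OCc2ccccc2)c(OC)c1 | intermediate
15 | lithium Z-enolate of imide 13 | [Li]O/C(=C\Cc1ccc(O[C@@H]2CO[C@H](c3ccccc3)O[C@@H]2c2ccc(OCc3ccccc3)c(OC)c2)c(OC)c1)N1[C@@H](Cc2ccccc2)COC1=O | intermediate
16 | lithium enolate of ester 14 (O–Li trans to the benzylic carbon) | [Li]O/C(OC)=C/Cc1ccc(OCc2ccccc2)c(OC)c1 | intermediate
17 | (4S)-4-benzyl-3-[(2R,3RS)-4-ArA-2-(ArB-methyl)-3-(methoxycarbonyl)butanoyl]-1,3-oxazolidin-2-one (C3 left undefined: epimer mixture) | COC(=O)C(Cc1ccc(OCc2ccccc2)c(OC)c1)[C@@H](Cc1ccc(O[C@@H]2CO[C@H](c3ccccc3)O[C@@H]2c2ccc(OCc3ccccc3)c(OC)c2)c(OC)c1)C(=O)N1[C@@H](Cc2ccccc2)COC1=O | intermediate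
18 | methyl (2RS,3R)-2-(ArA-methyl)-4-ArB-3-(hydroxymethyl)butanoate (C2 left undefined: epimer mixture) | COC(=O)C(Cc1ccc(OCc2ccccc2)c(OC)c1)[C@@H](Cc1ccc(O[C@@H]2CO[C@H](c3ccccc3)O[C@@H]2c2ccc(OCc3ccccc3)c(OC)c2)c(OC)c1)CO | intermediate
19 | (3R,4R)-3-(4-benzyloxy-3-methoxybenzyl)-4-[4-{[(2S,4R,5R)-4-(4-benzyloxy-3-methoxyphenyl)-2-phenyl-1,3-dioxan-5-yl]oxy}-3-methoxybenzyl]oxolan-2-one | COc1cc(C[C@H]2C(=O)OC[C@@H]2Cc2ccc(O[C@@H]3CO[C@H](c4ccccc4)O[C@@H]3c3ccc(OCc4ccccc4)c(OC)c3)c(OC)c2)ccc1OCc1ccccc1 | intermediate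
20 | (3R,4R)-4-[4-{[(1R,2R)-1,3-dihydroxy-1-(4-hydroxy-3-methoxyphenyl)propan-2-yl]oxy}-3-methoxybenzyl]-3-(4-hydroxy-3-methoxybenzyl)oxolan-2-one | COc1cc(C[C@H]2C(=O)OC[C@@H]2Cc2ccc(O[C@H](CO)[C@H](O)c3ccc(O)c(OC)c3)c(OC)c2)ccc1O | target

**Step count**
Total: 10 steps. Longest linear sequence: 9 steps (1 → 2 → 3 → 4 → 5 → 7 → 8 → 9 → 10); step 6 is the one-step side branch.

**Three steps most likely to fail**

Step 7 (oxidative heterocoupling). The risks are homodimer formation, a modest yield with so large an imide, and incomplete facial control in a radical-type bond formation. Because 13 already carries fixed stereocentres, a wrong-face product would be a separable diastereomer and would not erode enantiopurity.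

The fallback sets out from 13 and comes back at 19. Imide 13 is deprotonated with NaN(SiMe3)2 (THF, −78 °C) and the Z-enolate is alkylated with tert-butyl bromoacetate, an α-carbonyl cation equivalent, so the α,α′ bond is still made with reversed polarity at one carbon. This gives (4S)-4-benzyl-3-[(2R)-2-(ArB-methyl)-4-tert-butoxy-4-oxobutanoyl]-1,3-oxazolidin-2-one F1. LiBH4/MeOH (Et2O, 0 °C) reduces only the imide to tert-butyl (3R)-4-ArB-3-(hydroxymethyl)butanoate F2. Catalytic KOtBu in THF closes it to (4R)-4-(ArB-methyl)oxolan-2-one F3. Its lithium enolate (LiN(SiMe3)2, THF, −78 °C) is alkylated anti to the C4 substituent with 4-benzyloxy-3-methoxybenzyl bromide F4 (from the commercial benzyl alcohol and PBr3), which gives trans-lactone 19 directly.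

Step 8 (imide reduction beside a methyl ester). The risks are slow reduction of the hindered, doubly branched imide, endocyclic opening of the oxazolidinone, or partial ester reduction.

The fallback sets out from 17 and comes back at 18. LiOH/H2O2 (THF/H2O, 0 °C) cleaves only the imide to the half-ester (2R,3RS)-4-ArA-2-(ArB-methyl)-3-(methoxycarbonyl)butanoic acid F5. BH3·SMe2 (THF, 0 °C) then reduces the free carboxylic acid in the presence of the methyl ester to give 18, or its lactone, which step 9 accepts equally.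

Step 10 (global hydrogenolysis). The risk is loss of the C7 oxygen, since the C7–O bond is itself a benzylic ether while the acetal is in place and an electron-rich benzylic alcohol afterwards.

The fallback sets out from 19 and comes back at 20. The acetal is removed hydrolytically first (80 % aqueous AcOH, 40 °C) to give (3R,4R)-3-(4-benzyloxy-3-methoxybenzyl)-4-[4-{[(1R,2R)-1-(4-benzyloxy-3-methoxyphenyl)-1,3-dihydroxypropan-2-yl]oxy}-3-methoxybenzyl]oxolan-2-one F6. The two remaining aryl benzyl ethers are then cleaved by catalytic transfer hydrogenolysis (palladium on carbon, cyclohexa-1,4-diene, EtOH, rt), which is self-limiting and gives 20.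

**Further compounds**
F1 | step 7 | (4S)-4-benzyl-3-[(2R)-2-(ArB-methyl)-4-tert-butoxy-4-oxobutanoyl]-1,3-oxazolidin-2-one | CC(C)(C)OC(=O)C[C@@H](Cc1ccc(O[C@@H]2CO[C@H](c3ccccc3)O[C@@H]2c2ccc(OCc3ccccc3)c(OC)c2)c(OC)c1)C(=O)N1[C@@H](Cc2ccccc2)COC1=O
F2 | step 7 | tert-butyl (3R)-4-ArB-3-(hydroxymethyl)butanoate | CC(C)(C)OC(=O)C[C@@H](Cc1ccc(O[C@@H]2CO[C@H](c3ccccc3)O[C@@H]2c2ccc(OCc3ccccc3)c(OC)c2)c(OC)c1)CO
F3 | step 7 | (4R)-4-(ArB-methyl)oxolan-2-one | O=C1C[C@@H](Cc2ccc(O[C@@H]3CO[C@H](c4ccccc4)O[C@@H]3c3ccc(OCc4ccccc4)c(OC)c3)c(OC)c2)CO1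
F4 | step 7 | 4-benzyloxy-3-methoxybenzyl bromide | BrCc1ccc(OCc2ccccc2)c(OC)c1
F5 | step 8 | (2R,3RS)-4-ArA-2-(ArB-methyl)-3-(methoxycarbonyl)butanoic acid | COC(=O)C(Cc1ccc(OCc2ccccc2)c(OC)c1)[C@@H](Cc1ccc(O[C@@H]2CO[C@H](c3ccccc3)O[C@@H]2c2ccc(OCc3ccccc3)c(OC)c2)c(OC)c1)C(=O)O
F6 | step 10 | (3R,4R)-3-(4-benzyloxy-3-methoxybenzyl)-4-[4-{[(1R,2R)-1-(4-benzyloxy-3-methoxyphenyl)-1,3-dihydroxypropan-2-yl]oxy}-3-methoxybenzyl]oxolan-2-one | COc1cc(C[C@H]2C(=O)OC[C@@H]2Cc2ccc(O[C@H](CO)[C@H](O)c3ccc(OCc4ccccc4)c(OC)c3)c(OC)c2)ccc1OCc1ccccc1
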